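**Assumption:** the target has no stereocentre and no stereogenic double bond (the prenyl alkene carries two identical methyl groups), so no stereocontrol is needed and the route makes the single achiral compound.

## Retrosynthetic overview

- Target 15 ← bis-MOM ether 14 ← iodide 13 (prenyl at C6' by Stille coupling) ← aldehyde 12 (CHO at C2' by Vilsmeier formylation) ← benzophenone 10.
- Key disconnection: the bond from ring A C6 to the ketone carbon. C6 sits between C1–OMe and C5–OH, so the aroyl group is first placed on the C5 oxygen (ester 7) and then moved to C6 by a 1,3 O→C shift (anionic Fries) triggered by Br/Li exchange.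
- Ring B C1' is meta to both oxygens (C3', C5') and cannot be reached by electrophilic substitution, so it enters as the carboxyl carbon of 3,5-dihydroxybenzoic acid.
- Ester 7 ← phenol 3 (3-methoxy-5-methylphenol; ortho,ortho-dibromination, then chlorination of the last free position) + acid 6.
- No ring is built; both arenes are bought, and the Br that does not exchange becomes the C4 bromine of the target.

Key step: step 5

## Route

Step 1
Reactants: 1 3-methoxy-5-methylphenol
Product: 2 2,6-dibromo-3-methoxy-5-methylphenol
Conditions: NBS (2.05 equiv), i-Pr2NH (10 mol %), CH2Cl2, 0 °C to rt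
Reagents that add atoms: N-bromosuccinimide, O=C1CCC(=O)N1Br
Why: Amine-mediated ortho-selective bromination of a phenol (hydrogen-bonded N-bromoamine delivers Br to both positions next to OH); the para position is shielded by OMe and Me.

Step 2
Reactants: 2 2,6-dibromo-3-methoxy-5-methylphenol
Product: 3 2,6-dibromo-4-chloro-3-methoxy-5-methylphenol
Conditions: SO2Cl2 (1.1 equiv), CH2Cl2, 0 °C to rt, dark
Reagents that add atoms: sulfuryl chloride, O=S(=O)(Cl)Cl
Why: Electrophilic aromatic chlorination at the only remaining ring position, which is para to OH and ortho to OMe, so the regiochemistry is forced.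

Step 3
Reactants: 4 3,5-dihydroxybenzoic acid
Product: 6 3,5-bis(methoxymethoxy)benzoic acid, via methoxymethyl 3,5-bis(methoxymethoxy)benzoate 5 (not isolated)
Conditions: MOMCl (3.5 equiv), i-Pr2NEt, CH2Cl2, 0 °C to rt; then LiOH, THF/MeOH/H2O, rt; 1 M HCl to pH 4 at 0 °C
Reagents that add atoms: chloromethyl methyl ether, COCCl; lithium hydroxide, [Li+].[OH-]
Why: Exhaustive O-alkylation followed by saponification of the labile MOM ester; the aryl MOM ethers are stable to base and to brief cold acidification.

Step 4
Reactants: 3 2,6-dibromo-4-chloro-3-methoxy-5-methylphenol; 6 3,5-bis(methoxymethoxy)benzoic acid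
Product: 7 2,6-dibromo-4-chloro-3-methoxy-5-methylphenyl 3,5-bis(methoxymethoxy)benzoate
Conditions: DCC, DMAP (1 equiv), CH2Cl2, rt
Reagents that add atoms: none
Why: Steglich esterification; the acidic, hindered phenol is acylated through the acylpyridinium ion under neutral conditions that leave the MOM ethers intact.

Step 5
Reactants: 7 2,6-dibromo-4-chloro-3-methoxy-5-methylphenyl 3,5-bis(methoxymethoxy)benzoate
Product: 10 [3-bromo-5-chloro-2-hydroxy-6-methoxy-4-methylphenyl][3,5-bis(methoxymethoxy)phenyl]methanone, via aryllithium 8 (not isolated), via lithium phenolate 9 (not isolated)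
Conditions: n-BuLi (1.05 equiv), THF, −100 °C, 20 min; then −100 to 0 °C; sat. aq NH4Cl
Reagents that add atoms: none
Why: Bromine–lithium exchange at the bromine flanked by OMe and the acyloxy group gives aryllithium 8, which attacks the neighbouring ester carbonyl through a four-membered tetrahedral intermediate; its collapse moves the aroyl group from oxygen to carbon and releases phenolate 9. The closest known reaction type is the anionic ortho-Fries rearrangement of o-bromoaryl esters triggered by halogen–metal exchange. No ring is closed and no stereocentre is formed. The step needs exchange at C2–Br rather than C6–Br or C–Cl, and exchange faster than addition of n-BuLi to the ester; the two ortho oxygens (inductive stabilisation and chelation of Li) should favour the C2 site, and Br/Li exchange at −100 °C should outrun carbonyl addition. The ester is non-enolisable and its ring B ortho positions are unsubstituted, so the carbonyl stays accessible to the internal nucleophile. The shift makes the ketone between two ortho substituents, frees the C5 phenol and leaves the second bromine where the target needs it.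

Step 6
Reactants: 10 [3-bromo-5-chloro-2-hydroxy-6-methoxy-4-methylphenyl][3,5-bis(methoxymethoxy)phenyl]methanone
Product: 12 2-(3-bromo-5-chloro-2-hydroxy-6-methoxy-4-methylbenzoyl)-4,6-bis(methoxymethoxy)benzaldehyde, via aryl iminium chloride 11 (not isolated)
Conditions: POCl3 (3 equiv), DMF, 0 to 50 °C; ice-water, NaOAc to pH 5
Reagents that add atoms: N,N-dimethylformamide, CN(C)C=O; water, O
Why: Vilsmeier–Haack formylation; ring A has no free position, and on ring B the site ortho to one OMOM and para to the other (next to the aroyl group) should be preferred over the site between the two OMOM groups, as with 3,5-dialkoxybenzoates.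

Step 7
Reactants: 12 2-(3-bromo-5-chloro-2-hydroxy-6-methoxy-4-methylbenzoyl)-4,6-bis(methoxymethoxy)benzaldehyde
Product: 13 2-(3-bromo-5-chloro-2-hydroxy-6-methoxy-4-methylbenzoyl)-3-iodo-4,6-bis(methoxymethoxy)benzaldehyde
Conditions: NIS (1.1 equiv), TFA (10 mol %), MeCN, 0 °C to rt
Reagents that add atoms: N-iodosuccinimide, O=C1CCC(=O)N1I
Why: Electrophilic iodination of a 2,4-dialkoxybenzaldehyde at its 5-type position (para to the OMOM next to CHO, ortho to the other OMOM), the usual site for such rings; it is done before the prenyl alkene is present.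

Step 8
Reactants: 13 2-(3-bromo-5-chloro-2-hydroxy-6-methoxy-4-methylbenzoyl)-3-iodo-4,6-bis(methoxymethoxy)benzaldehyde
Product: 14 2-(3-bromo-5-chloro-2-hydroxy-6-methoxy-4-methylbenzoyl)-4,6-bis(methoxymethoxy)-3-(3-methylbut-2-en-1-yl)benzaldehyde
Conditions: tributyl(3-methylbut-2-en-1-yl)stannane (1.5 equiv), Pd2(dba)3 (5 mol %), P(2-furyl)3 (20 mol %), DMF, 60 °C
Reagents that add atoms: tributyl(3-methylbut-2-en-1-yl)stannane, CCCC[Sn](CCCC)(CCCC)CC=C(C)C
Why: Stille coupling; oxidative addition should occur at the C–I bond well before the hindered, electron-rich C–Br bond of ring A, and prenylstannanes normally transfer the linear prenyl group.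

Step 9
Reactants: 14 2-(3-bromo-5-chloro-2-hydroxy-6-methoxy-4-methylbenzoyl)-4,6-bis(methoxymethoxy)-3-(3-methylbut-2-en-1-yl)benzaldehyde
Product: 15 Pestalone G, 2-(3-bromo-5-chloro-2-hydroxy-6-methoxy-4-methylbenzoyl)-4,6-dihydroxy-3-(3-methylbut-2-en-1-yl)benzaldehyde
Conditions: HCl (0.5 M) in MeOH/THF, 40 °C, monitored; aqueous work-up
Reagents that add atoms: none
Why: Acid-catalysed transacetalisation removes both MOM groups; dilute acid at moderate temperature is commonly tolerated by ortho-prenyl phenols, and the ring A methyl ether is inert.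

## Compound list

1 | 3-methoxy-5-methylphenol | COc1cc(C)cc(O)c1 | starting material
2 | 2,6-dibromo-3-methoxy-5-methylphenol | COc1cc(C)c(Br)c(O)c1Br | intermediate
3 | 2,6-dibromo-4-chloro-3-methoxy-5-methylphenol | COc1c(Cl)c(C)c(Br)c(O)c1Br | intermediate
4 | 3,5-dihydroxybenzoic acid | OC(=O)c1cc(O)cc(O)c1 | starting material
5 | methoxymethyl 3,5-bis(methoxymethoxy)benzoate (not isolated) | COCOC(=O)c1cc(OCOC)cc(OCOC)c1 | intermediate
6 | 3,5-bis(methoxymethoxy)benzoic acid | COCOc1cc(OCOC)cc(C(=O)O)c1 | intermediate
7 | 2,6-dibromo-4-chloro-3-methoxy-5-methylphenyl 3,5-bis(methoxymethoxy)benzoate | COCOc1cc(OCOC)cc(C(=O)Oc2c(Br)c(C)c(Cl)c(OC)c2Br)c1 | intermediate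
8 | 2-lithio aryl ester (3-bromo-5-chloro-2-lithio-6... numbered as in 7: 6-bromo-4-chloro-2-lithio-3-methoxy-5-methylphenyl 3,5-bis(methoxymethoxy)benzoate; not isolated) | COCOc1cc(OCOC)cc(C(=O)Oc2c(Br)c(C)c(Cl)c(OC)c2[Li])c1 | intermediate
9 | lithium phenolate of 10 (not isolated) | COCOc1cc(OCOC)cc(C(=O)c2c([O-])c(Br)c(C)c(Cl)c2OC)c1.[Li+] | intermediate
10 | [3-bromo-5-chloro-2-hydroxy-6-methoxy-4-methylphenyl][3,5-bis(methoxymethoxy)phenyl]methanone | COCOc1cc(OCOC)cc(C(=O)c2c(O)c(Br)c(C)c(Cl)c2OC)c1 | intermediate
11 | N,N-dimethyl aryl-methaniminium chloride at C2' of 10 (not isolated) | COCOc1cc(OCOC)c(C=[N+](C)C)c(C(=O)c2c(O)c(Br)c(C)c(Cl)c2OC)c1.[Cl-] | intermediate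
12 | 2-(3-bromo-5-chloro-2-hydroxy-6-methoxy-4-methylbenzoyl)-4,6-bis(methoxymethoxy)benzaldehyde | COCOc1cc(OCOC)c(C=O)c(C(=O)c2c(O)c(Br)c(C)c(Cl)c2OC)c1 | intermediate
13 | 2-(3-bromo-5-chloro-2-hydroxy-6-methoxy-4-methylbenzoyl)-3-iodo-4,6-bis(methoxymethoxy)benzaldehyde | COCOc1cc(OCOC)c(I)c(C(=O)c2c(O)c(Br)c(C)c(Cl)c2OC)c1C=O | intermediate
14 | 2-(3-bromo-5-chloro-2-hydroxy-6-methoxy-4-methylbenzoyl)-4,6-bis(methoxymethoxy)-3-(3-methylbut-2-en-1-yl)benzaldehyde | COCOc1cc(OCOC)c(CC=C(C)C)c(C(=O)c2c(O)c(Br)c(C)c(Cl)c2OC)c1C=O | intermediate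
15 | Pestalone G | COc1c(Cl)c(C)c(Br)c(O)c1C(=O)c1c(C=O)c(O)cc(O)c1CC=C(C)C | target

## Step count and risks

Total step count: 9. Longest linear sequence: 8 (steps 1, 2, 4, 5, 6, 7, 8, 9).

Steps most likely to fail:

1. Step 5. The exchange may occur partly at the other bromine (giving the isomeric ketone after migration), or n-BuLi may add to the ester carbonyl before exchange. Fallback: an intermolecular acylation without an internal electrophile. It sets out from 3, which is O-allylated (allyl bromide, K2CO3, acetone) to 1-(allyloxy)-2,6-dibromo-4-chloro-3-methoxy-5-methylbenzene F1. Acid 6 is converted (CDI, then MeNHOMe·HCl) to N-methoxy-N-methyl-3,5-bis(methoxymethoxy)benzamide F2. F1 is treated with n-BuLi in Et2O at −78 °C, where the aryllithium can equilibrate to the more stable site between the two oxygens, and F2 is added to give [2-(allyloxy)-3-bromo-5-chloro-6-methoxy-4-methylphenyl][3,5-bis(methoxymethoxy)phenyl]methanone F3. Deallylation (Pd(PPh3)4, morpholine, THF, rt) returns to the route at 10.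

2. Step 6. The aroyl-deactivated, hindered ring may formylate slowly, and the heat and HCl of the Vilsmeier conditions may cleave a MOM ether. Fallback: a carbonylative formylation in place of electrophilic substitution. It sets out from 10, which is iodinated (NIS, cat. TFA, MeCN) to [3-bromo-5-chloro-2-hydroxy-6-methoxy-4-methylphenyl][2-iodo-3,5-bis(methoxymethoxy)phenyl]methanone F4. Pd-catalysed reductive carbonylation of the C–I bond (Pd(PPh3)4, CO 1–3 atm, Bu3SnH added slowly, toluene, 50 °C) then gives the aldehyde and returns to the route at 12.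

3. Step 8. The prenyl group may transfer through its γ-terminus (reverse-prenyl isomer), and coupling at the doubly ortho-substituted iodide may be slow. Fallback: allylation followed by olefin cross-metathesis. It sets out from 13, which is coupled with allyltributylstannane under the same Stille conditions to 3-allyl-2-(3-bromo-5-chloro-2-hydroxy-6-methoxy-4-methylbenzoyl)-4,6-bis(methoxymethoxy)benzaldehyde F5. Cross-metathesis with excess 2-methyl-2-butene (Grubbs second-generation catalyst, CH2Cl2, 40 °C) returns to the route at 14.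

## Further compounds

F1 | step 5 | 1-(allyloxy)-2,6-dibromo-4-chloro-3-methoxy-5-methylbenzene | C=CCOc1c(Br)c(C)c(Cl)c(OC)c1Br
F2 | step 5 | N-methoxy-N-methyl-3,5-bis(methoxymethoxy)benzamide | COCOc1cc(OCOC)cc(C(=O)N(C)OC)c1
F3 | step 5 | [2-(allyloxy)-3-bromo-5-chloro-6-methoxy-4-methylphenyl][3,5-bis(methoxymethoxy)phenyl]methanone | C=CCOc1c(Br)c(C)c(Cl)c(OC)c1C(=O)c1cc(OCOC)cc(OCOC)c1
F4 | step 6 | [3-bromo-5-chloro-2-hydroxy-6-methoxy-4-methylphenyl][2-iodo-3,5-bis(methoxymethoxy)phenyl]methanone | COCOc1cc(OCOC)c(I)c(C(=O)c2c(O)c(Br)c(C)c(Cl)c2OC)c1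
F5 | step 8 | 3-allyl-2-(3-bromo-5-chloro-2-hydroxy-6-methoxy-4-methylbenzoyl)-4,6-bis(methoxymethoxy)benzaldehyde | COCOc1cc(OCOC)c(CC=C)c(C(=O)c2c(O)c(Br)c(C)c(Cl)c2OC)c1C=O
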